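Ring A of the target is lettered a to f (a carries the butyryl group, b an OH, c the CH2 bridge, d an OH, e the two methyl groups, f is the ring C=O); it is a 6,6-dimethylcyclohexa-2,4-dienone whose quaternary carbon e forbids aromatisation, so it is what a dienylketene six-electron closure delivers directly.
Retrosynthesis: with the hydroxyls masked as enol ethers and the butyryl as a silylated carbinol, ring A is cut at bonds f–a, b–c and e–f into a 3-ethoxy-4,4-dimethylcyclobutenone (carbons c to f, bridge, ring B) and a 1-methoxyalkyne (carbons a and b, side chain).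
The cyclobutenone is cut into dimethylketene and an ethoxyalkyne, the ethoxyalkyne at its CH2–C(sp) bond into a bromomethyl ring B and a stannyl ynol ether, and ring B goes back to 2,4,6-trihydroxyacetophenone.
Forward: ring B is set up first by dearomatising C-methylation, the four-membered ring follows by [2+2] cycloaddition, ring A is closed last, and desilylation, oxidation and hydrolysis finish the synthesis.
Stereochemistry: the target has no stereocentre; the carbinol carbon brought in with the alkyne is racemic and is erased by oxidation.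

Key step: step 9

Assumption: the double O-methylation of step 2 is drawn as the 3,5-dimethoxy-2,4-dienone; a positional isomer of the enol ethers would pass through steps 3 to 11 in the same way and converge in the hydrolysis of step 12.
Abbreviation: RB = 3-acetyl-2,6-dimethoxy-5,5-dimethyl-4-oxocyclohexa-2,6-dien-1-yl (protected ring B).

Step 1
Reactants: 1 2,4,6-trihydroxyacetophenone
Product: 2 2-acetyl-3,5-dihydroxy-4,6,6-trimethylcyclohexa-2,4-dien-1-one
Conditions: MeI (3.2 equiv), NaOMe, MeOH, 0 °C to rt
Reagents that add atoms: iodomethane, CI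
Why: Exhaustive C-methylation of an acylphloroglucinol polyanion, in which the second methyl on one ring carbon dearomatises the ring and leaves the third on the remaining free carbon.

Step 2
Reactants: 2 2-acetyl-3,5-dihydroxy-4,6,6-trimethylcyclohexa-2,4-dien-1-one
Product: 3 2-acetyl-3,5-dimethoxy-4,6,6-trimethylcyclohexa-2,4-dien-1-one
Conditions: Me3SiCHN2 (excess), MeOH/PhMe, 0 °C to rt
Reagents that add atoms: trimethylsilyldiazomethane, C[Si](C)(C)C=[N+]=[N-]
Why: Diazoalkane O-methylation of an enolised β-triketone, in which both acidic enol hydroxyls protonate the reagent and are methylated on oxygen, avoiding the C-methylation that MeI and base would cause.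

Step 3
Reactants: 3 2-acetyl-3,5-dimethoxy-4,6,6-trimethylcyclohexa-2,4-dien-1-one
Product: 4 2-acetyl-4-(bromomethyl)-3,5-dimethoxy-6,6-dimethylcyclohexa-2,4-dien-1-one
Conditions: NBS (1.05 equiv), AIBN (cat.), PhCF3, 80 °C, hν
Reagents that add atoms: N-bromosuccinimide, O=C1CCC(=O)N1Br
Why: Wohl–Ziegler bromination, directed to the ring methyl because it holds the only allylic hydrogens (the gem-dimethyl carbon is quaternary, the acetyl methyl is not allylic) and its radical is delocalised over the dienone.

Step 4
Reactants: 5 ethoxyacetylene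
Product: 7 tributyl(ethoxyethynyl)stannane, via (ethoxyethynyl)lithium 6 (not isolated)
Conditions: n-BuLi, THF, −78 °C; then Bu3SnCl, −78 °C to rt
Reagents that add atoms: chlorotributylstannane (Bu3SnCl), CCCC[Sn](Cl)(CCCC)CCCC
Why: Deprotonation of the terminal alkyne and stannylation of the lithium acetylide, a standard preparation of alkynylstannanes.

Step 5
Reactants: 4 2-acetyl-4-(bromomethyl)-3,5-dimethoxy-6,6-dimethylcyclohexa-2,4-dien-1-one; 7 tributyl(ethoxyethynyl)stannane
Product: 8 2-acetyl-4-(3-ethoxyprop-2-yn-1-yl)-3,5-dimethoxy-6,6-dimethylcyclohexa-2,4-dien-1-one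
Conditions: Pd2(dba)3 (cat.), P(2-furyl)3, THF, 50 °C
Reagents that add atoms: none
Why: Stille coupling of an allylic bromide with an alkynylstannane (oxidative addition of zerovalent palladium, alkynyl transfer from tin, reductive elimination at the CH2 terminus), whose neutral conditions spare the acetyl and ring ketones that an alkali-metal acetylide would attack.

Step 6
Reactants: 8 2-acetyl-4-(3-ethoxyprop-2-yn-1-yl)-3,5-dimethoxy-6,6-dimethylcyclohexa-2,4-dien-1-one; 9 isobutyryl chloride
Product: 11 3-ethoxy-4,4-dimethyl-2-[(RB)methyl]cyclobut-2-en-1-one, via dimethylketene 10 (not isolated)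
Conditions: Et3N, CH2Cl2, 40 °C, slow addition of 9
Reagents that add atoms: none
Why: Ketene–alkoxyalkyne [2+2] cycloaddition, in which the ketene carbonyl carbon bonds to the nucleophilic CH2-bearing alkyne carbon and the CMe2 carbon to the ethoxy-bearing one, giving the 3-ethoxycyclobutenone regiochemistry.

Step 7
Reactants: 12 chloroacetaldehyde dimethyl acetal; 13 butanal
Product: 15 rac-1-methoxyhex-1-yn-3-ol, via (methoxyethynyl)lithium 14 (not isolated)
Conditions: LiNEt2 (3 equiv), THF, 0 °C; then 13, −78 to 0 °C; H2O
Reagents that add atoms: none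
Why: Twofold base-induced elimination (methanol, then HCl) gives the lithium alkoxyacetylide, which adds to the aldehyde (acetylide 1,2-addition) without facial control, acceptable because the carbinol is oxidised in step 11.

Step 8
Reactants: 15 rac-1-methoxyhex-1-yn-3-ol
Product: 16 rac-tert-butyl[(1-methoxyhex-1-yn-3-yl)oxy]dimethylsilane
Conditions: t-BuMe2SiCl, imidazole, DMF, 0 °C to rt
Reagents that add atoms: tert-butylchlorodimethylsilane, CC(C)(C)[Si](C)(C)Cl
Why: Silyl ether formation under basic conditions, which avoids acid-induced Meyer–Schuster rearrangement of the alkoxyalkynyl carbinol and removes the hydroxyl that ketenes would acylate in step 9.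

Step 9
Reactants: 11 3-ethoxy-4,4-dimethyl-2-[(RB)methyl]cyclobut-2-en-1-one; 16 rac-tert-butyl[(1-methoxyhex-1-yn-3-yl)oxy]dimethylsilane
Product: 20 2-[1-(tert-butyldimethylsilyloxy)butyl]-5-ethoxy-3-methoxy-6,6-dimethyl-4-[(RB)methyl]cyclohexa-2,4-dien-1-one (racemic), via vinylketene 17 (not isolated), via 4-alkenylcyclobutenone 18 (not isolated), via dienylketene 19 (not isolated)
Conditions: 16 (2.5 equiv), PhMe, 110 then 140 °C, sealed tube, Ar
Reagents that add atoms: none
Why: Proposed new method: heating should open 11 by four-electron electrocyclic cleavage of its C(=O)–CMe2 bond to vinylketene 17, whose ketene carbon (future ring A carbon f) is attacked by the nucleophilic carbon of ynol ether 16 (future carbon a) in a [2+2] cycloaddition that also joins the methoxy-bearing carbon (b) to the bridge-bearing carbon (c), giving 4-alkenylcyclobutenone 18; a second four-electron opening gives dienylketene 19, and ring A closes by thermal disrotatory six-electron electrocyclisation of the ketene carbon onto the CMe2 terminus (bond e–f). The closest known reaction type is the Danheiser benzannulation of cyclobutenones with alkynyl ethers, which ends in a phenol; here the closing terminus is quaternary, so the cascade should stop at the 6,6-dimethylcyclohexa-2,4-dienone. No stereocentre is created in 20: carbon e carries two methyl groups, the transient quaternary centre of 18 is lost on ring opening, and the racemic carbinol carbon of 16 is not touched. The step needs regioselectivity in the ketene–alkyne cycloaddition, secured by the polarisation of the ynol ether (the carbon remote from OMe is nucleophilic, the ketene carbonyl carbon electrophilic), and chemoselectivity for the alkyne over the push–pull enol ethers of ring B, secured by the much higher ketenophilicity of an ynol ether used in excess. Only the isomer of 19 with the ethoxyalkenyl group cis to the ketene-bearing carbon can cyclise, and reversible reclosure to 18 should feed the other isomer back. A methyl ynol ether is used because it has no β-hydrogen and so cannot lose an alkene by retro-ene fragmentation at this temperature.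

Step 10
Reactants: 20 2-[1-(tert-butyldimethylsilyloxy)butyl]-5-ethoxy-3-methoxy-6,6-dimethyl-4-[(RB)methyl]cyclohexa-2,4-dien-1-one
Product: 21 5-ethoxy-2-(1-hydroxybutyl)-3-methoxy-6,6-dimethyl-4-[(RB)methyl]cyclohexa-2,4-dien-1-one (racemic)
Conditions: Bu4NF, AcOH (1 equiv each), THF, 0 °C to rt
Reagents that add atoms: none
Why: Fluoride-induced cleavage of the silyl ether, buffered with acetic acid so that the vinylogous ester enol ethers and the acetyl group should remain untouched.

Step 11
Reactants: 21 5-ethoxy-2-(1-hydroxybutyl)-3-methoxy-6,6-dimethyl-4-[(RB)methyl]cyclohexa-2,4-dien-1-one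
Product: 22 2-butanoyl-5-ethoxy-3-methoxy-6,6-dimethyl-4-[(RB)methyl]cyclohexa-2,4-dien-1-one
Conditions: Dess–Martin periodinane, CH2Cl2, 0 °C to rt
Reagents that add atoms: none
Why: Dess–Martin oxidation of the secondary allylic carbinol to the butyryl ketone, mild enough for the four enol ethers, and removing the only stereocentre.

Step 12
Reactants: 22 2-butanoyl-5-ethoxy-3-methoxy-6,6-dimethyl-4-[(RB)methyl]cyclohexa-2,4-dien-1-one
Product: 23 2-acetyl-4-[(3-butanoyl-2,6-dihydroxy-5,5-dimethyl-4-oxocyclohexa-2,6-dien-1-yl)methyl]-3,5-dihydroxy-6,6-dimethylcyclohexa-2,4-dien-1-one (target CNP0085757.0)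
Conditions: 2 M aq. HCl, THF, 50 °C
Reagents that add atoms: water, O
Why: Acid hydrolysis of vinylogous esters (protonation on the conjugated carbonyl, addition of water at the alkoxy-bearing carbon, loss of alcohol), applied to all four enol ethers to release the two enolised triketone rings.

Compound list
1 | 2,4,6-trihydroxyacetophenone | CC(=O)c1c(O)cc(O)cc1O | starting material
2 | 2-acetyl-3,5-dihydroxy-4,6,6-trimethylcyclohexa-2,4-dien-1-one | CC(=O)C1=C(O)C(C)=C(O)C(C)(C)C1=O | intermediate
3 | 2-acetyl-3,5-dimethoxy-4,6,6-trimethylcyclohexa-2,4-dien-1-one | CC(=O)C1=C(OC)C(C)=C(OC)C(C)(C)C1=O | intermediate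
4 | 2-acetyl-4-(bromomethyl)-3,5-dimethoxy-6,6-dimethylcyclohexa-2,4-dien-1-one | CC(=O)C1=C(OC)C(CBr)=C(OC)C(C)(C)C1=O | intermediate
5 | ethoxyacetylene | CCOC#C | starting material
6 | (ethoxyethynyl)lithium | [Li]C#COCC | intermediate (not isolated)
7 | tributyl(ethoxyethynyl)stannane | CCOC#C[Sn](CCCC)(CCCC)CCCC | intermediate
8 | 2-acetyl-4-(3-ethoxyprop-2-yn-1-yl)-3,5-dimethoxy-6,6-dimethylcyclohexa-2,4-dien-1-one | CCOC#CCC1=C(OC)C(C)(C)C(=O)C(C(C)=O)=C1OC | intermediate
9 | isobutyryl chloride | CC(C)C(Cl)=O | starting material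
10 | dimethylketene | CC(C)=C=O | intermediate (not isolated)
11 | 3-ethoxy-4,4-dimethyl-2-[(RB)methyl]cyclobut-2-en-1-one | CCOC1=C(CC2=C(OC)C(C)(C)C(=O)C(C(C)=O)=C2OC)C(=O)C1(C)C | intermediate
12 | chloroacetaldehyde dimethyl acetal (2-chloro-1,1-dimethoxyethane) | COC(CCl)OC | starting material
13 | butanal | CCCC=O | starting material
14 | (methoxyethynyl)lithium | [Li]C#COC | intermediate (not isolated)
15 | rac-1-methoxyhex-1-yn-3-ol | CCCC(O)C#COC | intermediate
16 | rac-tert-butyl[(1-methoxyhex-1-yn-3-yl)oxy]dimethylsilane | CCCC(O[Si](C)(C)C(C)(C)C)C#COC | intermediate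
17 | 3-ethoxy-4-methyl-2-[(RB)methyl]penta-1,3-dien-1-one (vinylketene) | CCOC(=C(C)C)C(CC1=C(OC)C(C)(C)C(=O)C(C(C)=O)=C1OC)=C=O | intermediate (not isolated)
18 | 2-[1-(tert-butyldimethylsilyloxy)butyl]-4-(1-ethoxy-2-methylprop-1-en-1-yl)-3-methoxy-4-[(RB)methyl]cyclobut-2-en-1-one (racemic, both diastereomers) | CCCC(O[Si](C)(C)C(C)(C)C)C1=C(OC)C(CC2=C(OC)C(C)(C)C(=O)C(C(C)=O)=C2OC)(C(OCC)=C(C)C)C1=O | intermediate (not isolated)
19 | 2-[1-(tert-butyldimethylsilyloxy)butyl]-5-ethoxy-3-methoxy-6-methyl-4-[(RB)methyl]hepta-1,3,5-trien-1-one, ketene-bearing carbon and ethoxyalkenyl group cis on the central C=C (racemic dienylketene) | CCCC(O[Si](C)(C)C(C)(C)C)C(=C=O)/C(OC)=C(CC1=C(OC)C(C)(C)C(=O)C(C(C)=O)=C1OC)\C(OCC)=C(C)C | intermediate (not isolated)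
20 | 2-[1-(tert-butyldimethylsilyloxy)butyl]-5-ethoxy-3-methoxy-6,6-dimethyl-4-[(RB)methyl]cyclohexa-2,4-dien-1-one (racemic) | CCCC(O[Si](C)(C)C(C)(C)C)C1=C(OC)C(CC2=C(OC)C(C)(C)C(=O)C(C(C)=O)=C2OC)=C(OCC)C(C)(C)C1=O | intermediate
21 | 5-ethoxy-2-(1-hydroxybutyl)-3-methoxy-6,6-dimethyl-4-[(RB)methyl]cyclohexa-2,4-dien-1-one (racemic) | CCCC(O)C1=C(OC)C(CC2=C(OC)C(C)(C)C(=O)C(C(C)=O)=C2OC)=C(OCC)C(C)(C)C1=O | intermediate
22 | 2-butanoyl-5-ethoxy-3-methoxy-6,6-dimethyl-4-[(RB)methyl]cyclohexa-2,4-dien-1-one | CCCC(=O)C1=C(OC)C(CC2=C(OC)C(C)(C)C(=O)C(C(C)=O)=C2OC)=C(OCC)C(C)(C)C1=O | intermediate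
23 | 2-acetyl-4-[(3-butanoyl-2,6-dihydroxy-5,5-dimethyl-4-oxocyclohexa-2,6-dien-1-yl)methyl]-3,5-dihydroxy-6,6-dimethylcyclohexa-2,4-dien-1-one | CCCC(=O)C1=C(O)C(CC2=C(O)C(C)(C)C(=O)C(C(C)=O)=C2O)=C(O)C(C)(C)C1=O | target

Total step count: 12.
Longest linear sequence: 9 steps (steps 1, 2, 3, 5, 6, 9, 10, 11, 12, from 1 to 23).

Steps most likely to fail

Step 9. The vinylketene may isomerise by a 1,5-hydrogen shift from its cis methyl group faster than the alkyne traps it. The hindered cyclobutenone may open only at temperatures where the ynol ether oligomerises. Closure onto the fully substituted terminus may be slow, so that the alkenylcyclobutenone stalls. The fallback builds ring A by known acylfilicinic acid chemistry and sets out from bromide 4. Commercial 1-(2,4,6-trihydroxyphenyl)butan-1-one F1 would be C-dimethylated (MeI, 2 equiv, NaOMe, MeOH) to butyrylfilicinic acid F2. Its sodium salt (NaH, THF, 0 °C) would be C-alkylated at the free ring carbon by 4 to give the half-protected methylene-bridged dimer F3. Hydrolysis of the two methyl enol ethers of F3 (aq. HCl, THF) comes back to the route at 23.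

Step 3. Bromine may attack the methyl-bearing enol-ether ring carbon ionically, with loss of an O-methyl group, instead of abstracting an allylic hydrogen. The acetyl methyl may brominate through its enol, and the reactive allylic bromide may solvolyse on isolation. The fallback installs the one-carbon electrophile by a Mannich reaction and sets out from 1. C-dimethylation (MeI, 2 equiv, NaOMe, MeOH) would give acetylfilicinic acid F4. Aminomethylation of its free ring carbon with dimethylmethyleneiminium iodide (Eschenmoser's salt; MeCN, rt) would give the Mannich base 2-acetyl-4-[(dimethylamino)methyl]-3,5-dihydroxy-6,6-dimethylcyclohexa-2,4-dien-1-one F5. O-methylation with Me3SiCHN2 would give the dimethyl ether F6. Ethyl chloroformate (CH2Cl2, 0 °C to rt) would cleave the allylic C–N bond to the chloromethyl compound F7. Stille coupling of F7 with 7 under the conditions of step 5 comes back to the route at 8.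

Step 5. The stannane may protodestannylate, the ynol ether product may hydrate or isomerise to an allenyl ether during coupling or chromatography, and the bromide may homocouple. The fallback never makes a functionalised ynol ether; it sets out from 4 and uses 5 and 9. Dimethylketene (from 9 and Et3N) and ethoxyacetylene 5 would give 3-ethoxy-4,4-dimethylcyclobut-2-en-1-one F8. Mild acid hydrolysis would give the vinylogous acid 3-hydroxy-4,4-dimethylcyclobut-2-en-1-one F9. C-alkylation of its enolate with 4 (K2CO3, acetone) would give 3-hydroxy-4,4-dimethyl-2-[(RB)methyl]cyclobut-2-en-1-one F10. O-ethylation (Et3OBF4, i-Pr2NEt, CH2Cl2) has no regiochemical ambiguity, since the two oxygens of this dione are equivalent, and comes back to the route at 11.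

Further compounds
F1 | step 9 | 1-(2,4,6-trihydroxyphenyl)butan-1-one (purchased) | CCCC(=O)c1c(O)cc(O)cc1O
F2 | step 9 | butyrylfilicinic acid (2-butanoyl-3,5-dihydroxy-6,6-dimethylcyclohexa-2,4-dien-1-one) | CCCC(=O)C1=C(O)C=C(O)C(C)(C)C1=O
F3 | step 9 | 2-butanoyl-3,5-dihydroxy-6,6-dimethyl-4-[(RB)methyl]cyclohexa-2,4-dien-1-one | CCCC(=O)C1=C(O)C(CC2=C(OC)C(C)(C)C(=O)C(C(C)=O)=C2OC)=C(O)C(C)(C)C1=O
F4 | step 3 | acetylfilicinic acid (2-acetyl-3,5-dihydroxy-6,6-dimethylcyclohexa-2,4-dien-1-one) | CC(=O)C1=C(O)C=C(O)C(C)(C)C1=O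
F5 | step 3 | 2-acetyl-4-[(dimethylamino)methyl]-3,5-dihydroxy-6,6-dimethylcyclohexa-2,4-dien-1-one | CC(=O)C1=C(O)C(CN(C)C)=C(O)C(C)(C)C1=O
F6 | step 3 | 2-acetyl-4-[(dimethylamino)methyl]-3,5-dimethoxy-6,6-dimethylcyclohexa-2,4-dien-1-one | CC(=O)C1=C(OC)C(CN(C)C)=C(OC)C(C)(C)C1=O
F7 | step 3 | 2-acetyl-4-(chloromethyl)-3,5-dimethoxy-6,6-dimethylcyclohexa-2,4-dien-1-one | CC(=O)C1=C(OC)C(CCl)=C(OC)C(C)(C)C1=O
F8 | step 5 | 3-ethoxy-4,4-dimethylcyclobut-2-en-1-one | CCOC1=CC(=O)C1(C)C
F9 | step 5 | 3-hydroxy-4,4-dimethylcyclobut-2-en-1-one | OC1=CC(=O)C1(C)C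
F10 | step 5 | 3-hydroxy-4,4-dimethyl-2-[(RB)methyl]cyclobut-2-en-1-one | OC1=C(CC2=C(OC)C(C)(C)C(=O)C(C(C)=O)=C2OC)C(=O)C1(C)C
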